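In the noon run the target stopped climbing: it read 90.7% after 12.0 h and 90.1% after 15.0 h, while 7.0% of the starting material was still read. I took this stop to mean that second substrate is used one for one, which makes it the limiting reagent. So I defined the ceiling Y as second substrate charged over starting material charged, which for that run is 90.0%, close to those readings.

| setting | noon | summer | Tuesday's | Sunday's | Wednesday's | Thursday's |
|---|---|---|---|---|---|---|
| starting material | 11 mM | 5.5 mM | 11 mM | 11 mM | 11 mM | 11 mM |
| second substrate | 9.9 mM | 9.9 mM | 2.50 mM | 5.00 mM | 9.90 mM | 3.00 mM |
| free enzyme | 8.2 µM | 5.5 µM | 5.5 µM | 5.5 µM | 5.5 µM | 5.5 µM |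
| remark | run made earlier | run made earlier |  |  |  |  |
| time |  |  | 25 h | 25 h | 25 h | 25 h |

- noon (time / h: target / %, starting material / %): 1.00: 14.8, 85.7; 3.00: 40.5, 57.6; 5.00: 60.0, 38.9; 8.00: 79.8, 19.6; 12.0: 90.7, 9.4; 15.0: 90.1, 7.0
- summer (time / h: target / %, starting material / %): 1.00: 12.0, 86.4; 3.00: 37.3, 64.0; 5.00: 51.1, 47.7; 8.00: 70.6, 28.7; 12.0: 85.9, 15.1; 15.0: 93.3, 8.6

(scatter of a reading: 1 percentage point)

- ranking by amount of target, in percent of the starting material charged, from high to low, at 25 h (Tuesday's / Sunday's / Wednesday's / Thursday's)
- the amount of target, in percent of the starting material charged of the flask you put first, at 25 h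
- the amount of target, in percent of the starting material charged of the flask you put last, at 25 h

- the earlier runs were read with a standard deviation of 1 percentage point

A ceiling counts for a flask only if the flask reaches it in time, so I needed a clock. Between 3.00 h and 8.00 h the starting material of the noon run fell with a rate constant k, read as the logarithm of the ratio of its readings over the time between them, of 0.216 h⁻¹. Taking the rate as proportional to enzyme, I scaled this to 0.145 h⁻¹ for 5.5 µM. Wednesday's has the ceiling 90.0%, higher than Sunday's 45.5%, Thursday's 27.3% and Tuesday's 22.7%, so it needs the longest time, and first-order decay gives 15.9 h, shorter than the 25 h allowed.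

The weak link was trusting first-order decay to the very end, where second substrate thins out. So I reforged it from the noon run's own clock: its 12.0 h to the ceiling, stretched by the enzyme ratio, gives 17.9 h, still shorter than 25 h. I therefore committed to the ceilings themselves, in their order.

The forecast gave Wednesday's > Sunday's > Thursday's > Tuesday's, with 89% (85% to 92%) and 22.7% (21% to 24%), its top 1 point under my ceiling, on the ground that “the rate barely depends on the second substrate until it is nearly gone”.

The simulation gave Wednesday's > Sunday's > Thursday's > Tuesday's, with 90.0% for Wednesday's against its ceiling 90.0%, and 22.7% for Tuesday's against its 22.7%.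

    second substrate + first complex → spent catalyst (k = 0.0507 L mol⁻¹ min⁻¹)
    first complex ⇌ loaded enzyme + first product (K = 0.0270 M, k = 8.76 min⁻¹)
    second substrate + loaded enzyme ⇌ second complex (K = 1360 L mol⁻¹, k = 1.55 × 10⁵ L mol⁻¹ min⁻¹)
    starting material + free enzyme ⇌ first complex (K = 67.9 L mol⁻¹, k = 39800 L mol⁻¹ min⁻¹)
    second complex → free enzyme + target (k = 205 min⁻¹)

In Tuesday's the step from second complex to free enzyme and target ran while second substrate was there, and the midpoint of its turnover up to 25 h fell at 1.10 h. By 12.5 h Tuesday's second substrate stood at 0%, and the target stayed at 22.7% through 25.0 h, with 77.2% of the starting material unused and 79.5% of the catalyst held as loaded enzyme. A neighbour of Tuesday's with 6.2 mM of second substrate has the ceiling 56.4% and gave 56.4%.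

The numbers in the tables are simulated from invented constants, and the scatter is random.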